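The data were computed for substances that don't exist.

You read Friday's and Thursday's flasks at 3.0 h, long after the feed of 25 min has ended.

common to all: L 37 mM (fed, over 25 min)
- delta: Z 0.61 equiv; run made earlier
- zeta: Z 0.93 equiv; run made earlier
- epsilon: Z 0.95 equiv; run made earlier
- Friday's: Z 0.800 equiv; time 3.0 h
- Thursday's: Z 1.20 equiv; time 3.0 h

| run | time / min | L / % | D / % |
|---|---|---|---|
| delta | 8.00 | 27.9 | 4.5 |
| delta | 15.0 | 49.4 | 11.4 |
| delta | 25.0 | 77.4 | 20.3 |
| delta | 50.0 | 64.8 | 24.1 |
| delta | 90.0 | 58.7 | 20.5 |
| zeta | 20.0 | 55.0 | 23.7 |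
| zeta | 40.0 | 54.9 | 36.2 |
| zeta | 50.0 | 49.5 | 36.7 |
| zeta | 80.0 | 42.6 | 35.0 |
| zeta | 90.0 | 40.9 | 33.5 |
| epsilon | 8.00 | 26.5 | 5.6 |
| epsilon | 15.0 | 43.2 | 16.4 |
| epsilon | 25.0 | 67.0 | 29.9 |
| epsilon | 50.0 | 49.3 | 39.1 |
| epsilon | 90.0 | 39.8 | 34.3 |

(each reading ± 0.5 percentage points)

- a species is counted by the L in it: one E counts as two
- steps thought possible: L + Z -> X + D; L + D -> E; X -> J; D -> Q; Z + X <-> G
- percentages count the whole charge, also what has not yet gone in

1. part of the L that has reacted at the end, Friday's
2. part of the L that has reacted at the end, Thursday's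
3. what raising the equivalents of Z from its lowest to its highest value here does to the part of the L that has reacted (changes below 5 percentage points count as none) (it falls / it rises / no change)

1. Follow the first step, L + Z -> X + D. Each turn loses one L and makes one D. Each turn of L + D -> E loses one L and one D. With D -> Q neglected, first-step turnover is therefore the mean of reacted L and D.

2. In the epsilon run, this turnover averages 0.0126 min⁻¹ of the charge up to the end of the feed. The next interval reads 0.00538 min⁻¹, slower by a factor 2.34. The last reads 5.87 × 10⁻⁴ min⁻¹, slower by a further 9.16. Together that is a factor 21.4: the step is stopping.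

3. Take one Z per turn as the zero of the scale. The epsilon run should then stop near 0.95 equiv. Its turnover reads 47.2% at 90.0 min, half of that. The delta run reads 30.9%, against 30.5% for two Z per turn.

4. So count two Z per turn, the second bound as G, with Z as the limiting reagent. The stall turnover, the equivalents of Z divided by two, is 40.0% for Friday's and 60.0% for Thursday's.

5. My own reckoning stops there. L + D -> E adds to reacted L, and I put no figure on that. The stall gap of 20 percentage points exceeds the margin of 5 points, so I expect a rise.

The forecast gives 62% and 83%, and says it rises, on the ground that “each X formed ties up a second Z as G”.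

    L + Z → X + D (k = 1.60 M⁻¹ min⁻¹)
    L + D → E (k = 0.260 M⁻¹ min⁻¹)
    X → J (k = 0.0220 min⁻¹)
    D → Q (k = 2.70 × 10⁻⁵ min⁻¹)
    Z + X ⇌ G, settled at all times (K = 1.80 × 10⁵ M⁻¹)

Friday's reaches 62.3% and Thursday's 81.8%. On raising Z, the answer is: it rises, by 19 points. Thursday's stands above Friday's because of the difference in equivalents of Z: with Friday's Z it gives 62.3%. Without the association of Z + X to G, the gap between the two shrinks from 19 points to 7.4 points. Thursday's final turnover is 60.6%, against its stall turnover of 60.0%. In a flask like Thursday's with 0.480 equiv of Z, the stall turnover is 24.0%, and the turnover at 3.0 h stands at 25.6%.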